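**Plan**
- Retrosynthesis: the two acetates and the silyl groups on the C2 and C7 oxygens come off last. Then cut C12–C13 (Negishi coupling with a (Z)-vinyl iodide), C8=C17 (Mannich methylenation of a C7 ketone), C1–C10 (closure of ring A), C4–C5 (α-arylation of a lactone enolate) and C9–C11 (aryllithium plus ethylene oxide).
- Enabling feature: C10 is the quaternary ring-fusion carbon of ring B, carries the C20 methyl and lies para to the oxygen-bearing C7. Ring B is therefore a latent 4-methylphenol whose para carbon can be alkylated by C1 of a chain held on the neighbouring C5.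
- Forward: a flat arene (ring B) is joined to a chiral lactone, the lactone is opened to a C1 iodide, and dearomatising C1–C10 closure gives a bicyclic dienone (rings A and B). Dissolving-metal reduction then gives the trans-decalin, followed by the side chain, C17, the acetates and the C7 alcohol.
- Stereochemistry: C2 is bought (glutamic-acid-derived lactone). C4 follows by 1,3-induction in the arylation, C10 by a chair transition state in the key step, C5 and C9 by axial protonation in the Li/NH3 reduction, C7 by CBS reduction, and 13Z by stereoretentive coupling of a (Z)-iodide.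

Key step: step 11

Remark: labdane numbering is used throughout (C1–C10 decalin, C11–C16 side chain, C17 exocyclic CH2, C18 methyl and C19 oxymethyl on C4, C20 methyl on C10; β is the face of C20). Ar = 3-[2-(benzyloxy)ethyl]-5-(methoxymethoxy)-2-methylphenyl; Ar′ = 3-[2-(benzyloxy)ethyl]-5-hydroxy-2-methylphenyl; Ar″ = 3-[2-(benzyloxy)ethyl]-4,6-dibromo-5-hydroxy-2-methylphenyl.
Assumption: the C7 alcohol formed in step 12 is drawn as the equatorial 7β epimer expected from the reduction; this centre is erased again in step 14.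

**Step 1**
Reactants: 1 dibromocresol [3,5-dibromo-4-methylphenol]
Product: 2 MOM ether [1,3-dibromo-5-(methoxymethoxy)-2-methylbenzene]
Conditions: NaH, MOMCl, THF/DMF, 0 °C → rt
Reagents that add atoms: chloromethyl methyl ether, COCCl
Why: Williamson-type O-alkylation of the sodium phenoxide gives the MOM acetal, which tolerates the organolithium, enolate, hydride and silylation steps and is removed by mild Lewis acid in step 8.

**Step 2**
Reactants: 2 MOM ether [1,3-dibromo-5-(methoxymethoxy)-2-methylbenzene]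
Product: 4 arylethanol [2-[3-bromo-5-(methoxymethoxy)-2-methylphenyl]ethanol], via aryllithium 3 (not isolated)
Conditions: n-BuLi (1.05 equiv), THF, −78 °C; then ethylene oxide, −78 °C → rt; NH4Cl (aq)
Reagents that add atoms: ethylene oxide, C1CO1
Why: Bromine–lithium exchange on one of the two equivalent bromines (the aryllithium formed is deactivated toward a second exchange) followed by epoxide ring-opening attaches the two-carbon C11–C12 arm to the future C9.

**Step 3**
Reactants: 4 arylethanol [2-[3-bromo-5-(methoxymethoxy)-2-methylphenyl]ethanol]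
Product: 5 aryl bromide [1-[2-(benzyloxy)ethyl]-3-bromo-5-(methoxymethoxy)-2-methylbenzene]
Conditions: NaH, BnBr, Bu4NI (cat.), THF/DMF, 0 °C → rt
Reagents that add atoms: benzyl bromide, BrCc1ccccc1
Why: Williamson ether synthesis; the benzyl ether survives every step up to the dissolving-metal reduction, where it is removed without a separate operation.

**Step 4**
Reactants: 6 trityl lactone [(S)-5-(trityloxymethyl)dihydrofuran-2(3H)-one]
Product: 8 methyl lactone [(5S)-3-methyl-5-(trityloxymethyl)dihydrofuran-2(3H)-one as a mixture of C3 epimers], via lithium enolate 7 (not isolated)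
Conditions: LiN(iPr)2, THF, −78 °C; MeI, −78 → −40 °C
Reagents that add atoms: iodomethane, CI
Why: Alkylation of the lactone lithium enolate with iodomethane introduces the future C18 methyl; the epimer mixture is of no consequence because this centre is planarised again in step 5.

**Step 5**
Reactants: 8 methyl lactone [(5S)-3-methyl-5-(trityloxymethyl)dihydrofuran-2(3H)-one]; 5 aryl bromide [1-[2-(benzyloxy)ethyl]-3-bromo-5-(methoxymethoxy)-2-methylbenzene]
Product: 11 aryl lactone [(3S,5S)-3-Ar-3-methyl-5-(trityloxymethyl)dihydrofuran-2(3H)-one; Ar trans to CH2OTr], via lithium enolate 9 (not isolated), via zinc enolate 10 (not isolated)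
Conditions: LiN(iPr)2, THF, −78 °C; ZnCl2, → rt; Pd(dba)2 (5 mol %), P(tBu)3 (10 mol %), THF/toluene, 60 °C
Reagents that add atoms: none
Why: Palladium-catalysed α-arylation of the zinc enolate (enolate cross-coupling) builds the quaternary C4 and the C4–C5 bond, and the bulky trityloxymethyl group on C2 shields one face of the planar enolate so that the aryl group should enter anti to it (1,3-induction as in other alkylations of this lactone enolate), leaving the methyl cis to C1.

**Step 6**
Reactants: 11 aryl lactone [(3S,5S)-3-Ar-3-methyl-5-(trityloxymethyl)dihydrofuran-2(3H)-one]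
Product: 12 diol [(2S,4S)-2-Ar-2-methyl-5-(trityloxy)pentane-1,4-diol]
Conditions: LiAlH4, THF, 0 °C → rt
Reagents that add atoms: none
Why: Hydride reduction of the lactone to the 1,4-diol liberates the C19 and C2 hydroxyls without touching a stereocentre.

**Step 7**
Reactants: 12 diol [(2S,4S)-2-Ar-2-methyl-5-(trityloxy)pentane-1,4-diol]
Product: 14 bis-silyl ether [(2S,4S)-2-Ar-1-(tert-butyldimethylsilyloxy)-2-methyl-4-(triisopropylsilyloxy)-5-(trityloxy)pentane], via mono-TBS ether 13 (not isolated)
Conditions: TBSCl (1.1 equiv), imidazole, CH2Cl2, 0 °C; then 2,6-lutidine, iPr3SiOTf, 0 °C → rt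
Reagents that add atoms: tert-butyldimethylsilyl chloride, CC(C)(C)[Si](C)(C)Cl; triisopropylsilyl triflate, CC(C)[Si](OS(=O)(=O)C(F)(F)F)(C(C)C)C(C)C
Why: Silyl ether formation in one flask: the primary C19 hydroxyl reacts first with the silyl chloride and the hindered secondary C2 hydroxyl then requires the silyl triflate, giving two silyl ethers of different lability for separate release in steps 19 and 22.

**Step 8**
Reactants: 14 bis-silyl ether [(2S,4S)-2-Ar-1-(tert-butyldimethylsilyloxy)-2-methyl-4-(triisopropylsilyloxy)-5-(trityloxy)pentane]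
Product: 15 phenol alcohol [(2S,4S)-4-Ar′-5-(tert-butyldimethylsilyloxy)-4-methyl-2-(triisopropylsilyloxy)pentan-1-ol]
Conditions: ZnBr2, n-PrSH, CH2Cl2, 0 °C
Reagents that add atoms: none
Why: Zinc bromide activates the MOM acetal and the trityl ether and the thiol captures the methoxymethyl and trityl cations (Lewis-acid-mediated acetal and trityl ether cleavage), conditions that leave silyl and benzyl ethers intact.

**Step 9**
Reactants: 15 phenol alcohol [(2S,4S)-4-Ar′-5-(tert-butyldimethylsilyloxy)-4-methyl-2-(triisopropylsilyloxy)pentan-1-ol]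
Product: 16 iodide [(2S,4S)-2-Ar′-1-(tert-butyldimethylsilyloxy)-5-iodo-2-methyl-4-(triisopropylsilyloxy)pentane]
Conditions: PPh3, I2, imidazole (premixed), CH2Cl2, 0 °C
Reagents that add atoms: iodine, II
Why: Appel iodination converts the only aliphatic hydroxyl into the primary iodide that serves as the electrophile for ring closure; the phenol does not undergo substitution.

**Step 10**
Reactants: 16 iodide [(2S,4S)-2-Ar′-1-(tert-butyldimethylsilyloxy)-5-iodo-2-methyl-4-(triisopropylsilyloxy)pentane]
Product: 17 dibromophenol iodide [(2S,4S)-2-Ar″-1-(tert-butyldimethylsilyloxy)-5-iodo-2-methyl-4-(triisopropylsilyloxy)pentane]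
Conditions: NBS (2.1 equiv), CH2Cl2, 0 °C → rt
Reagents that add atoms: N-bromosuccinimide, O=C1CCC(=O)N1Br
Why: Electrophilic aromatic bromination of the phenol occurs at both ortho positions (C6 and C8) because the para position carries the C20 methyl, and the two bromines serve as temporary blocking groups for step 11.

**Step 11**
Reactants: 17 dibromophenol iodide [(2S,4S)-2-Ar″-1-(tert-butyldimethylsilyloxy)-5-iodo-2-methyl-4-(triisopropylsilyloxy)pentane]
Product: 19 dibromodienone [12-(benzyloxy)-6,8-dibromo-19-(tert-butyldimethylsilyloxy)-2α-(triisopropylsilyloxy)-13,14,15,16,17-pentanorlabda-5,8-dien-7-one], via caesium phenoxide 18 (not isolated)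
Conditions: Cs2CO3 (1.5 equiv), DMF (0.01 M), 60 °C
Reagents that add atoms: none
Why: Cs2CO3 deprotonates the acidic 2,6-dibromophenol and the ambident phenoxide 18 attacks the primary iodide carbon C1 through its para carbon C10 in an intramolecular SN2 reaction, which breaks the aromaticity of ring B and gives the cross-conjugated dienone. The closest known reaction type is the intramolecular para-C-alkylation of phenoxides by tethered primary halides or sulfonates (alkylative dearomatisation). Ring A closes in the 6-exo-tet mode, the leaving iodide lying outside the new six-membered ring C1–C2–C3–C4–C5–C10. The only new stereocentre, C10, is set by the chair-like transition state of ring A: attack must come perpendicular to the arene plane, so the C20 methyl becomes axial on ring A, and the chair that keeps the bulky C2 silyloxy group equatorial places C20 syn to the axial CH2OTBS on C4 and anti to the C2 oxygen, whereas the other chair would stack C20, the C4 methyl and the silyloxy group on one face. The step needs C- over O-alkylation, para (C10) over ortho (C6) attack and one face of C10: O-alkylation would require a meta-bridged eight-membered ring, the ortho carbons C6 and C8 carry the bromine blockers from step 10, and the face follows from the C2 and C4 stereocentres as described.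

**Step 12**
Reactants: 19 dibromodienone [12-(benzyloxy)-6,8-dibromo-19-(tert-butyldimethylsilyloxy)-2α-(triisopropylsilyloxy)-13,14,15,16,17-pentanorlabda-5,8-dien-7-one]
Product: 20 decalin diol [19-(tert-butyldimethylsilyloxy)-2α-(triisopropylsilyloxy)-13,14,15,16,17-pentanorlabdane-7β,12-diol; 5α-H and 9α-H]
Conditions: Li (excess), NH3(l)/THF, EtOH, −78 → −33 °C; NH4Cl
Reagents that add atoms: none
Why: Dissolving-metal (Birch-type) reduction in the presence of ethanol should cleave both vinylic C–Br bonds, reduce the two enone double bonds in turn with axial protonation of the β-carbons C5 and C9 from the α face (trans ring fusion and equatorial C9 arm, the thermodynamically favoured arrangement), take the ketone to the equatorial alcohol and cleave the benzyl ether.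

**Step 13**
Reactants: 20 decalin diol [19-(tert-butyldimethylsilyloxy)-2α-(triisopropylsilyloxy)-13,14,15,16,17-pentanorlabdane-7β,12-diol]
Product: 21 iodo alcohol [19-(tert-butyldimethylsilyloxy)-12-iodo-2α-(triisopropylsilyloxy)-13,14,15,16,17-pentanorlabdan-7β-ol]
Conditions: PPh3, I2, imidazole, CH2Cl2, 0 °C
Reagents that add atoms: iodine, II
Why: Appel iodination is selective for the unhindered primary C12 hydroxyl over the ring secondary C7 hydroxyl at low temperature.

**Step 14**
Reactants: 21 iodo alcohol [19-(tert-butyldimethylsilyloxy)-12-iodo-2α-(triisopropylsilyloxy)-13,14,15,16,17-pentanorlabdan-7β-ol]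
Product: 22 iodo ketone [19-(tert-butyldimethylsilyloxy)-12-iodo-2α-(triisopropylsilyloxy)-13,14,15,16,17-pentanorlabdan-7-one]
Conditions: Dess–Martin periodinane, NaHCO3, CH2Cl2, rt
Reagents that add atoms: none
Why: Dess–Martin oxidation returns the C7 ketone under neutral conditions that tolerate the alkyl iodide and the silyl ethers.

**Step 15**
Reactants: 23 butynol [but-2-yn-1-ol]
Product: 25 vinyl iodide [(Z)-3-iodobut-2-en-1-ol], via alkenylaluminate 24 (not isolated)
Conditions: NaAlH2(OCH2CH2OMe)2, Et2O, 0 °C → rt; then I2, THF, −78 °C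
Reagents that add atoms: iodine, II
Why: Hydroxyl-directed trans-hydroalumination of the propargylic alcohol places aluminium on the distal alkyne carbon within a five-membered aluminate, and iodinolysis with retention gives the (Z)-iodide in which iodine is cis to the CH2OH group.

**Step 16**
Reactants: 25 vinyl iodide [(Z)-3-iodobut-2-en-1-ol]
Product: 26 silyl vinyl iodide [(Z)-tert-butyl[(3-iodobut-2-en-1-yl)oxy]dimethylsilane]
Conditions: TBSCl, imidazole, CH2Cl2, rt
Reagents that add atoms: tert-butyldimethylsilyl chloride, CC(C)(C)[Si](C)(C)Cl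
Why: Standard silylation masks the hydroxyl so that it does not protonate the organozinc reagent in step 17.

**Step 17**
Reactants: 22 iodo ketone [19-(tert-butyldimethylsilyloxy)-12-iodo-2α-(triisopropylsilyloxy)-13,14,15,16,17-pentanorlabdan-7-one]; 26 silyl vinyl iodide [(Z)-tert-butyl[(3-iodobut-2-en-1-yl)oxy]dimethylsilane]
Product: 28 side-chain ketone [15,19-bis(tert-butyldimethylsilyloxy)-2α-(triisopropylsilyloxy)-17-norlabd-13Z-en-7-one], via alkylzinc iodide 27 (not isolated)
Conditions: Zn dust, LiCl, THF, 40 °C; then Pd(PPh3)4 (5 mol %), THF, rt → 50 °C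
Reagents that add atoms: none
Why: Negishi coupling: zinc inserts into the primary C–I bond in the presence of the ketone, and the palladium-catalysed sp3–sp2 coupling proceeds with retention of the vinyl iodide geometry, so C12 ends cis to C15 (13Z).

**Step 18**
Reactants: 28 side-chain ketone [15,19-bis(tert-butyldimethylsilyloxy)-2α-(triisopropylsilyloxy)-17-norlabd-13Z-en-7-one]
Product: 32 methylene ketone [15,19-bis(tert-butyldimethylsilyloxy)-2α-(triisopropylsilyloxy)labda-8(17),13Z-dien-7-one], via lithium enolate 29 (not isolated), via Mannich base 30 (not isolated), via ammonium iodide 31 (not isolated)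
Conditions: LiN(SiMe3)2, THF, −78 °C; CH2=NMe2+ I−, −78 °C → rt; then MeI, CH2Cl2, rt; then NaHCO3 (aq)
Reagents that add atoms: Eschenmoser's salt (N,N-dimethylmethyleneiminium iodide), C=[N+](C)C.[I-]
Why: Mannich methylenation with Eschenmoser's salt followed by quaternisation and β-elimination installs C17; enolisation should occur toward C8 because the axial C6–H is shielded by the syn-axial C19 and C20 groups and because the C7–C8 enolate is the less strained one in a trans-decalin, as in 3-oxo-5α-steroids that react at C2.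

**Step 19**
Reactants: 32 methylene ketone [15,19-bis(tert-butyldimethylsilyloxy)-2α-(triisopropylsilyloxy)labda-8(17),13Z-dien-7-one]
Product: 33 keto diol [15,19-dihydroxy-2α-(triisopropylsilyloxy)labda-8(17),13Z-dien-7-one]
Conditions: HF·pyridine, pyridine, THF, 0 °C → rt
Reagents that add atoms: none
Why: Fluoride-mediated desilylation under buffered conditions removes the two primary TBS ethers much faster than the secondary TIPS ether.

**Step 20**
Reactants: 33 keto diol [15,19-dihydroxy-2α-(triisopropylsilyloxy)labda-8(17),13Z-dien-7-one]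
Product: 34 keto diacetate [7-oxo-2α-(triisopropylsilyloxy)labda-8(17),13Z-diene-15,19-diyl diacetate]
Conditions: Ac2O, pyridine, DMAP (cat.), CH2Cl2, 0 °C
Reagents that add atoms: acetic anhydride, CC(=O)OC(C)=O
Why: Acylation of the two primary alcohols, the only free hydroxyls at this stage, installs both acetates of the target.

**Step 21**
Reactants: 34 keto diacetate [7-oxo-2α-(triisopropylsilyloxy)labda-8(17),13Z-diene-15,19-diyl diacetate]
Product: 35 allylic alcohol [7α-hydroxy-2α-(triisopropylsilyloxy)labda-8(17),13Z-diene-15,19-diyl diacetate]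
Conditions: (S)-2-methyl-CBS-oxazaborolidine [(S)-1-methyl-3,3-diphenyltetrahydro-1H,3H-pyrrolo[1,2-c][1,3,2]oxazaborole] (0.2 equiv), catecholborane, toluene, −78 °C
Reagents that add atoms: none
Why: Corey–Bakshi–Shibata reduction is 1,2-selective for enones and catalyst-controlled: with the alkylidene-bearing C8 side as the large group, the (S)-catalyst should deliver hydride to the β face (equatorial attack) and give the axial 7α (7R) alcohol, while catecholborane at −78 °C leaves acetates and alkenes untouched.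

**Step 22**
Reactants: 35 allylic alcohol [7α-hydroxy-2α-(triisopropylsilyloxy)labda-8(17),13Z-diene-15,19-diyl diacetate]
Product: 36 target [2α,7α-dihydroxylabda-8(17),13Z-diene-15,19-diyl diacetate]
Conditions: Bu4NF, AcOH (1:1), THF, rt → 40 °C
Reagents that add atoms: none
Why: Acetic-acid-buffered fluoride cleaves the secondary TIPS ether while the acetates survive, and acyl migration to the C2 hydroxyl is not possible because it lies trans to and remote from the C19 acetate.

**Compound list**
1 | 3,5-dibromo-4-methylphenol | Cc1c(Br)cc(O)cc1Br | starting material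
2 | 1,3-dibromo-5-(methoxymethoxy)-2-methylbenzene | Cc1c(Br)cc(OCOC)cc1Br | intermediate
3 | 3-bromo-5-(methoxymethoxy)-2-methylphenyllithium | [Li]c1cc(OCOC)cc(Br)c1C | intermediate
4 | 2-[3-bromo-5-(methoxymethoxy)-2-methylphenyl]ethanol | Cc1c(Br)cc(OCOC)cc1CCO | intermediate
5 | 1-[2-(benzyloxy)ethyl]-3-bromo-5-(methoxymethoxy)-2-methylbenzene | Cc1c(Br)cc(OCOC)cc1CCOCc1ccccc1 | intermediate
6 | (S)-5-(trityloxymethyl)dihydrofuran-2(3H)-one | O=C1CC[C@@H](COC(c2ccccc2)(c2ccccc2)c2ccccc2)O1 | starting material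
7 | lithium enolate of 6 | [Li]OC1=CC[C@@H](COC(c2ccccc2)(c2ccccc2)c2ccccc2)O1 | intermediate
8 | (5S)-3-methyl-5-(trityloxymethyl)dihydrofuran-2(3H)-one (C3 epimers) | CC1C[C@@H](COC(c2ccccc2)(c2ccccc2)c2ccccc2)OC1=O | intermediate
9 | lithium enolate of 8 | [Li]OC1=C(C)C[C@@H](COC(c2ccccc2)(c2ccccc2)c2ccccc2)O1 | intermediate
10 | chlorozinc enolate of 8 | Cl[Zn]OC1=C(C)C[C@@H](COC(c2ccccc2)(c2ccccc2)c2ccccc2)O1 | intermediate
11 | (3S,5S)-3-Ar-3-methyl-5-(trityloxymethyl)dihydrofuran-2(3H)-one (Ar trans to CH2OTr) | O=C1[C@](C)(c2cc(OCOC)cc(CCOCc3ccccc3)c2C)C[C@@H](COC(c2ccccc2)(c2ccccc2)c2ccccc2)O1 | intermediate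
12 | (2S,4S)-2-Ar-2-methyl-5-(trityloxy)pentane-1,4-diol | OC[C@](C)(c1cc(OCOC)cc(CCOCc2ccccc2)c1C)C[C@H](O)COC(c1ccccc1)(c1ccccc1)c1ccccc1 | intermediate
13 | (2S,4S)-4-Ar-5-(tert-butyldimethylsilyloxy)-4-methyl-1-(trityloxy)pentan-2-ol | CC(C)(C)[Si](C)(C)OC[C@](C)(c1cc(OCOC)cc(CCOCc2ccccc2)c1C)C[C@H](O)COC(c1ccccc1)(c1ccccc1)c1ccccc1 | intermediate
14 | (2S,4S)-2-Ar-1-(tert-butyldimethylsilyloxy)-2-methyl-4-(triisopropylsilyloxy)-5-(trityloxy)pentane | CC(C)(C)[Si](C)(C)OC[C@](C)(c1cc(OCOC)cc(CCOCc2ccccc2)c1C)C[C@H](O[Si](C(C)C)(C(C)C)C(C)C)COC(c1ccccc1)(c1ccccc1)c1ccccc1 | intermediate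
15 | (2S,4S)-4-Ar′-5-(tert-butyldimethylsilyloxy)-4-methyl-2-(triisopropylsilyloxy)pentan-1-ol | CC(C)(C)[Si](C)(C)OC[C@](C)(c1cc(O)cc(CCOCc2ccccc2)c1C)C[C@H](O[Si](C(C)C)(C(C)C)C(C)C)CO | intermediate
16 | (2S,4S)-2-Ar′-1-(tert-butyldimethylsilyloxy)-5-iodo-2-methyl-4-(triisopropylsilyloxy)pentane | CC(C)(C)[Si](C)(C)OC[C@](C)(c1cc(O)cc(CCOCc2ccccc2)c1C)C[C@H](O[Si](C(C)C)(C(C)C)C(C)C)CI | intermediate
17 | (2S,4S)-2-Ar″-1-(tert-butyldimethylsilyloxy)-5-iodo-2-methyl-4-(triisopropylsilyloxy)pentane | CC(C)(C)[Si](C)(C)OC[C@](C)(c1c(Br)c(O)c(Br)c(CCOCc2ccccc2)c1C)C[C@H](O[Si](C(C)C)(C(C)C)C(C)C)CI | intermediate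
18 | caesium phenoxide of 17 | CC(C)(C)[Si](C)(C)OC[C@](C)(c1c(Br)c([O-])c(Br)c(CCOCc2ccccc2)c1C)C[C@H](O[Si](C(C)C)(C(C)C)C(C)C)CI.[Cs+] | intermediate
19 | 12-(benzyloxy)-6,8-dibromo-19-(tert-butyldimethylsilyloxy)-2α-(triisopropylsilyloxy)-13,14,15,16,17-pentanorlabda-5,8-dien-7-one (10β-methyl) | O=C1C(Br)=C2[C@@](C)(CO[Si](C)(C)C(C)(C)C)C[C@H](O[Si](C(C)C)(C(C)C)C(C)C)C[C@]2(C)C(CCOCc3ccccc3)=C1Br | intermediate
20 | 19-(tert-butyldimethylsilyloxy)-2α-(triisopropylsilyloxy)-13,14,15,16,17-pentanorlabdane-7β,12-diol (5α-H, 9α-H) | C1[C@@H](O)C[C@H]2[C@@](C)(CO[Si](C)(C)C(C)(C)C)C[C@H](O[Si](C(C)C)(C(C)C)C(C)C)C[C@]2(C)[C@H]1CCO | intermediate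
21 | 19-(tert-butyldimethylsilyloxy)-12-iodo-2α-(triisopropylsilyloxy)-13,14,15,16,17-pentanorlabdan-7β-ol | C1[C@@H](O)C[C@H]2[C@@](C)(CO[Si](C)(C)C(C)(C)C)C[C@H](O[Si](C(C)C)(C(C)C)C(C)C)C[C@]2(C)[C@H]1CCI | intermediate
22 | 19-(tert-butyldimethylsilyloxy)-12-iodo-2α-(triisopropylsilyloxy)-13,14,15,16,17-pentanorlabdan-7-one | C1C(=O)C[C@H]2[C@@](C)(CO[Si](C)(C)C(C)(C)C)C[C@H](O[Si](C(C)C)(C(C)C)C(C)C)C[C@]2(C)[C@H]1CCI | intermediate
23 | but-2-yn-1-ol | CC#CCO | starting material
24 | sodium alkenylaluminate from 23 (five-membered C–Al–O ring, two 2-methoxyethoxy ligands) | CC1=CCO[Al-]1(OCCOC)OCCOC.[Na+] | intermediate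
25 | (Z)-3-iodobut-2-en-1-ol | I/C(C)=C\CO | intermediate
26 | (Z)-tert-butyl[(3-iodobut-2-en-1-yl)oxy]dimethylsilane | I/C(C)=C\CO[Si](C)(C)C(C)(C)C | intermediate
27 | C12 alkylzinc iodide from 22 | C1C(=O)C[C@H]2[C@@](C)(CO[Si](C)(C)C(C)(C)C)C[C@H](O[Si](C(C)C)(C(C)C)C(C)C)C[C@]2(C)[C@H]1CC[Zn]I | intermediate
28 | 15,19-bis(tert-butyldimethylsilyloxy)-2α-(triisopropylsilyloxy)-17-norlabd-13Z-en-7-one | C1C(=O)C[C@H]2[C@@](C)(CO[Si](C)(C)C(C)(C)C)C[C@H](O[Si](C(C)C)(C(C)C)C(C)C)C[C@]2(C)[C@H]1CC/C(C)=C\CO[Si](C)(C)C(C)(C)C | intermediate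
29 | C7–C8 lithium enolate of 28 | C1=C(O[Li])C[C@H]2[C@@](C)(CO[Si](C)(C)C(C)(C)C)C[C@H](O[Si](C(C)C)(C(C)C)C(C)C)C[C@]2(C)[C@H]1CC/C(C)=C\CO[Si](C)(C)C(C)(C)C | intermediate
30 | 8-(dimethylaminomethyl) ketone (Mannich base of 28, C8 epimers) | CN(C)CC1C(=O)C[C@H]2[C@@](C)(CO[Si](C)(C)C(C)(C)C)C[C@H](O[Si](C(C)C)(C(C)C)C(C)C)C[C@]2(C)[C@H]1CC/C(C)=C\CO[Si](C)(C)C(C)(C)C | intermediate
31 | 8-(trimethylammoniomethyl) ketone iodide | C[N+](C)(C)CC1C(=O)C[C@H]2[C@@](C)(CO[Si](C)(C)C(C)(C)C)C[C@H](O[Si](C(C)C)(C(C)C)C(C)C)C[C@]2(C)[C@H]1CC/C(C)=C\CO[Si](C)(C)C(C)(C)C.[I-] | intermediate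
32 | 15,19-bis(tert-butyldimethylsilyloxy)-2α-(triisopropylsilyloxy)labda-8(17),13Z-dien-7-one | C=C1C(=O)C[C@H]2[C@@](C)(CO[Si](C)(C)C(C)(C)C)C[C@H](O[Si](C(C)C)(C(C)C)C(C)C)C[C@]2(C)[C@H]1CC/C(C)=C\CO[Si](C)(C)C(C)(C)C | intermediate
33 | 15,19-dihydroxy-2α-(triisopropylsilyloxy)labda-8(17),13Z-dien-7-one | C=C1C(=O)C[C@H]2[C@@](C)(CO)C[C@H](O[Si](C(C)C)(C(C)C)C(C)C)C[C@]2(C)[C@H]1CC/C(C)=C\CO | intermediate
34 | 7-oxo-2α-(triisopropylsilyloxy)labda-8(17),13Z-diene-15,19-diyl diacetate | C=C1C(=O)C[C@H]2[C@@](C)(COC(C)=O)C[C@H](O[Si](C(C)C)(C(C)C)C(C)C)C[C@]2(C)[C@H]1CC/C(C)=C\COC(C)=O | intermediate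
35 | 7α-hydroxy-2α-(triisopropylsilyloxy)labda-8(17),13Z-diene-15,19-diyl diacetate | C=C1[C@H](O)C[C@H]2[C@@](C)(COC(C)=O)C[C@H](O[Si](C(C)C)(C(C)C)C(C)C)C[C@]2(C)[C@H]1CC/C(C)=C\COC(C)=O | intermediate
36 | 2α,7α-dihydroxylabda-8(17),13Z-diene-15,19-diyl diacetate (2R,4S,5R,7R,9R,10S) | C=C1[C@H](O)C[C@H]2[C@@](C)(COC(C)=O)C[C@H](O)C[C@]2(C)[C@H]1CC/C(C)=C\COC(C)=O | target

**Step count and risks**
Total step count: 22. Longest linear sequence: 19 steps (steps 1–3, 5–14 and 17–22).

The three steps most likely to fail: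

Step 11. The C-alkylation may be too slow, because the doubly brominated phenoxide is a weak carbon nucleophile and the iodide is β-branched, so that decomposition competes with ring closure. The fallback abandons the bromine blockers. It sets out from 16, which is cyclised as its potassium phenoxide (KOtBu, tBuOH/THF, reflux) to the bromine-free dienone [12-(benzyloxy)-19-(tert-butyldimethylsilyloxy)-2α-(triisopropylsilyloxy)-13,14,15,16,17-pentanorlabda-5,8-dien-7-one] F1. The more nucleophilic phenoxide should alkylate faster, at the price of competing attack by the now free ortho carbon C6; the rearomatised tetralin phenol from that pathway is removed by chromatography. F1 is then reduced under the conditions of step 12 and comes back to the route at 20.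

Step 5. Reductive elimination at the congested quaternary centre next to the ortho methyl of the aryl group may be slow, or the facial selectivity of the arylation may be poor. The fallback reverses the order in which the two C4 substituents arrive, so that the stereocentre is set by a simple enolate methylation. It sets out from 5 and the enantiomeric lactone [(R)-5-(trityloxymethyl)dihydrofuran-2(3H)-one] F2. F2 is arylated with 5 under the conditions of step 5, now forming only a tertiary centre, to the α-aryl lactone [(5R)-3-Ar-5-(trityloxymethyl)dihydrofuran-2(3H)-one, C3 epimers] F3. Methylation of its lithium enolate (LiN(iPr)2, MeI, THF, −78 °C) should occur anti to the trityloxymethyl group and give the lactone [(3S,5R)-3-Ar-3-methyl-5-(trityloxymethyl)dihydrofuran-2(3H)-one] F4, which has the correct C4 but the wrong C2 configuration. LiAlH4 gives the diol [(2S,4R)-2-Ar-2-methyl-5-(trityloxy)pentane-1,4-diol] F5, and TBSCl/imidazole the primary silyl ether [(2R,4S)-4-Ar-5-(tert-butyldimethylsilyloxy)-4-methyl-1-(trityloxy)pentan-2-ol] F6. A Mitsunobu reaction (4-nitrobenzoic acid, PPh3, DIAD, THF) inverts C2 and gives the 4-nitrobenzoate of 13 F7. K2CO3 in MeOH cleaves the ester and the fallback comes back to the route at 13, which is silylated to 14 as in the second half of step 7.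

Step 21. Hydride may attack from the α face (axial attack, the intrinsic preference of this ketone toward small hydride donors) and override the catalyst, or conjugate reduction of the exocyclic enone may compete. The fallback accepts the intrinsic preference and inverts afterwards. It sets out from 34: Luche reduction (NaBH4, CeCl3·7H2O, MeOH, −78 °C) should give the equatorial alcohol [7β-hydroxy-2α-(triisopropylsilyloxy)labda-8(17),13Z-diene-15,19-diyl diacetate] F8. Mitsunobu inversion with chloroacetic acid (PPh3, DIAD, toluene) gives the axial ester [7α-(chloroacetoxy)-2α-(triisopropylsilyloxy)labda-8(17),13Z-diene-15,19-diyl diacetate] F9. The much more labile chloroacetate is then cleaved in the presence of the two acetates (K2CO3 cat., MeOH, −10 °C), and the fallback comes back to the route at 35.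

**Further compounds**
F1 | step 11 | 12-(benzyloxy)-19-(tert-butyldimethylsilyloxy)-2α-(triisopropylsilyloxy)-13,14,15,16,17-pentanorlabda-5,8-dien-7-one | O=C1C=C2[C@@](C)(CO[Si](C)(C)C(C)(C)C)C[C@H](O[Si](C(C)C)(C(C)C)C(C)C)C[C@]2(C)C(CCOCc3ccccc3)=C1
F2 | step 5 | (R)-5-(trityloxymethyl)dihydrofuran-2(3H)-one | O=C1CC[C@H](COC(c2ccccc2)(c2ccccc2)c2ccccc2)O1
F3 | step 5 | (5R)-3-Ar-5-(trityloxymethyl)dihydrofuran-2(3H)-one (C3 epimers) | O=C1C(c2cc(OCOC)cc(CCOCc3ccccc3)c2C)C[C@H](COC(c2ccccc2)(c2ccccc2)c2ccccc2)O1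
F4 | step 5 | (3S,5R)-3-Ar-3-methyl-5-(trityloxymethyl)dihydrofuran-2(3H)-one | O=C1[C@](C)(c2cc(OCOC)cc(CCOCc3ccccc3)c2C)C[C@H](COC(c2ccccc2)(c2ccccc2)c2ccccc2)O1
F5 | step 5 | (2S,4R)-2-Ar-2-methyl-5-(trityloxy)pentane-1,4-diol | OC[C@](C)(c1cc(OCOC)cc(CCOCc2ccccc2)c1C)C[C@@H](O)COC(c1ccccc1)(c1ccccc1)c1ccccc1
F6 | step 5 | (2R,4S)-4-Ar-5-(tert-butyldimethylsilyloxy)-4-methyl-1-(trityloxy)pentan-2-ol | CC(C)(C)[Si](C)(C)OC[C@](C)(c1cc(OCOC)cc(CCOCc2ccccc2)c1C)C[C@@H](O)COC(c1ccccc1)(c1ccccc1)c1ccccc1
F7 | step 5 | 4-nitrobenzoate of 13 (C2 inverted relative to F6) | CC(C)(C)[Si](C)(C)OC[C@](C)(c1cc(OCOC)cc(CCOCc2ccccc2)c1C)C[C@H](OC(=O)c1ccc(cc1)[N+](=O)[O-])COC(c1ccccc1)(c1ccccc1)c1ccccc1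
F8 | step 21 | 7β-hydroxy-2α-(triisopropylsilyloxy)labda-8(17),13Z-diene-15,19-diyl diacetate | C=C1[C@@H](O)C[C@H]2[C@@](C)(COC(C)=O)C[C@H](O[Si](C(C)C)(C(C)C)C(C)C)C[C@]2(C)[C@H]1CC/C(C)=C\COC(C)=O
F9 | step 21 | 7α-(chloroacetoxy)-2α-(triisopropylsilyloxy)labda-8(17),13Z-diene-15,19-diyl diacetate | C=C1[C@H](OC(=O)CCl)C[C@H]2[C@@](C)(COC(C)=O)C[C@H](O[Si](C(C)C)(C(C)C)C(C)C)C[C@]2(C)[C@H]1CC/C(C)=C\COC(C)=O
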